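**Strategy.** Locants: ring C1 (C=O), C2 (CMe), C3, C4, C5 (side-chain carbon), C6 (CH–O-senecioyl); side chain C7 (=CH2), C8 (CHOAc). The cyclohexanone ring is cut at C3–C4 and C5–C6. Both bonds form in a type 2 intramolecular Diels–Alder reaction that exploits the 1,5 relation of the C1 and C8 oxygens: a temporary diisopropylsilyl acetal joins the C1 enol oxygen of the diene C3=C2–C1=C6, already carrying the senecioate, to the C8 oxygen of a chiral-pool vinyl ketone C4=C5–C7(=O). The tether forces C5 onto C6 against the bimolecular preference and relays C8 to C5; the silicon leaves when the enone is unveiled.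

Key step: step 7

Remark on the chemistry: the enol silane of 5 is taken to form with Z geometry (silyloxy and acyloxy groups cis), as is usual for soft enolisation of α-oxygenated ketones.

Step 1
Reactants: 1 2-chloro-N-methoxy-N-methylacetamide; 2 3-methylbut-2-enoic acid
Product: 3 2-[methoxy(methyl)amino]-2-oxoethyl 3-methylbut-2-enoate
Conditions: K2CO3, NaI (10 mol%), DMF, 50 °C
Reagents that add atoms: none
Why: SN2 O-alkylation of the potassium carboxylate by the activated α-chloro amide (ester formation) should install at the outset the senecioate that ends on C6, and no stereocenter is formed.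

Step 2
Reactants: 3 2-[methoxy(methyl)amino]-2-oxoethyl 3-methylbut-2-enoate; 4 prop-1-en-2-ylmagnesium bromide
Product: 5 3-methyl-2-oxobut-3-en-1-yl 3-methylbut-2-enoate
Conditions: THF, −78 → −20 °C; then AcOH, aq. NH4Cl
Reagents that add atoms: none
Why: Weinreb ketone synthesis, in which the Grignard reagent adds once to the N-methoxy-N-methylamide through a stable magnesium chelate and at low temperature much faster than to the hindered conjugated ester, should give the isopropenyl ketone without a new stereocenter.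

Step 3
Reactants: 6 methyl (2R)-oxirane-2-carboxylate; 7 (2-methylprop-1-en-1-yl)magnesium bromide
Product: 8 methyl (2R)-2-hydroxy-5-methylhex-4-enoate
Conditions: CuI (10 mol%), THF, −40 °C; then aq. NH4Cl
Reagents that add atoms: none
Why: Copper-catalysed Grignard opening of the epoxide at its unsubstituted carbon (SN2) should give the α-hydroxy ester while the chiral-pool stereocenter, the future C8, is not touched.

Step 4
Reactants: 8 methyl (2R)-2-hydroxy-5-methylhex-4-enoate
Product: 9 (2R)-2-hydroxy-N-methoxy-N,5-dimethylhex-4-enamide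
Conditions: MeNHOMe·HCl (2 equiv), iPrMgCl (5 equiv), THF, −20 → 0 °C
Reagents that add atoms: N,O-dimethylhydroxylamine hydrochloride, CNOC.Cl
Why: Weinreb amide formation by aminolysis of the ester with the chloromagnesium amide made in the flask from MeNHOMe·HCl and iPrMgCl is established for unprotected α-hydroxy esters and leaves the stereocenter unchanged.

Step 5
Reactants: 9 (2R)-2-hydroxy-N-methoxy-N,5-dimethylhex-4-enamide; 10 ethenylmagnesium bromide
Product: 11 (4R)-4-hydroxy-7-methylocta-1,6-dien-3-one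
Conditions: THF, 0 °C; inverse quench into cold 1 M HCl
Reagents that add atoms: none
Why: Weinreb ketone synthesis with excess vinyl Grignard reagent on the magnesium alkoxide should stop at the ketone, the alkoxide protecting the adjacent C8 stereocenter from enolisation and the acidic inverse quench preventing conjugate addition of the released amine to the enone.

Step 6
Reactants: 5 3-methyl-2-oxobut-3-en-1-yl 3-methylbut-2-enoate; 11 (4R)-4-hydroxy-7-methylocta-1,6-dien-3-one
Product: 13 (1Z)-3-methyl-2-[({[(4R)-7-methyl-3-oxoocta-1,6-dien-4-yl]oxy}di(propan-2-yl)silyl)oxy]buta-1,3-dien-1-yl 3-methylbut-2-enoate, via enol silyl triflate 12 (not isolated)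
Conditions: iPr2Si(OTf)2, Et3N, CH2Cl2, −40 → 0 °C; then 11, 2,6-lutidine, −78 → 0 °C
Reagents that add atoms: di(propan-2-yl)silanediyl bis(trifluoromethanesulfonate), CC(C)[Si](OS(=O)(=O)C(F)(F)F)(OS(=O)(=O)C(F)(F)F)C(C)C
Why: Soft enolisation of the α-acyloxy ketone with the silyl bis(triflate) and Et3N (silyl enol ether formation) should give the Z enol silyl triflate, whose remaining Si–OTf bond then silylates the secondary alcohol of 11, so that one silicon atom links the C1 enol oxygen to the C8 oxygen without creating a stereocenter.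

Step 7
Reactants: 13 (1Z)-3-methyl-2-[({[(4R)-7-methyl-3-oxoocta-1,6-dien-4-yl]oxy}di(propan-2-yl)silyl)oxy]buta-1,3-dien-1-yl 3-methylbut-2-enoate
Product: 14 (5R,7R,11R)-10-methyl-5-(3-methylbut-2-en-1-yl)-6-oxo-3,3-di(propan-2-yl)-2,4-dioxa-3-silabicyclo[5.3.1]undec-1(10)-en-11-yl 3-methylbut-2-enoate (bridged cycloadduct; C6 ester cis to the C5–C7 bond)
Conditions: toluene (0.005 M), BHT (cat.), 100 °C
Reagents that add atoms: none
Why: Thermal type 2 intramolecular Diels–Alder reaction in which the 2-silyloxy diene C3=C2–C1=C6 and the vinyl ketone C4=C5 combine in one concerted but asynchronous [4+2] event that forms C3–C4 and C5–C6 and leaves the C1=C2 silyl enol ether in a defined position. The closest known reaction type is the type 2 intramolecular Diels–Alder reaction of 2-substituted dienes through disposable silyl acetal tethers, which gives 1,3-bridged adducts. The cyclohexene closes by suprafacial [4+2] addition, and the eight-membered dioxasila ring (C1, O, Si, O, C8, C7, C5, C6) closes in the 1,3-bridged mode because the five-atom tether from C1 cannot deliver C5 to C3. C5 is controlled by the C8 stereocenter, since with the enone s-cis and the tether on the endo side the CH2CH=CMe2 group on C8 points away from the diene and from the C6 ester, which selects the diene face that gives the C5 configuration of the target. C6 is controlled by the Z geometry of the enol ether and the endo tether, so its ester is cis to the C5 branch and is corrected by epimerisation in step 10. The step needs regioselectivity against the electronically preferred 1,4 orientation and chemoselectivity against bimolecular or oxa-Diels–Alder pathways, which the short tether and high dilution are meant to secure.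

Step 8
Reactants: 14 (5R,7R,11R)-10-methyl-5-(3-methylbut-2-en-1-yl)-6-oxo-3,3-di(propan-2-yl)-2,4-dioxa-3-silabicyclo[5.3.1]undec-1(10)-en-11-yl 3-methylbut-2-enoate
Product: 15 (5R,7S,11R)-10-methyl-5-(3-methylbut-2-en-1-yl)-6-methylidene-3,3-di(propan-2-yl)-2,4-dioxa-3-silabicyclo[5.3.1]undec-1(10)-en-11-yl 3-methylbut-2-enoate
Conditions: Cp2Ti(µ-CH2)(µ-Cl)AlMe2 (Tebbe reagent), pyridine (cat.), THF–toluene, −40 → 0 °C
Reagents that add atoms: Tebbe reagent Cp2Ti(µ-CH2)(µ-Cl)AlMe2, C=[Ti](C1C=CC=C1)C1C=CC=C1.C[Al](C)Cl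
Why: Tebbe methylenation converts the hindered, base-sensitive β-acyloxy ketone at C7 into the C7=CH2 alkene under non-basic conditions and faster than it attacks the esters, while the ring carbonyl stays masked as the silyl enol ether and no stereocenter changes.

Step 9
Reactants: 15 (5R,7S,11R)-10-methyl-5-(3-methylbut-2-en-1-yl)-6-methylidene-3,3-di(propan-2-yl)-2,4-dioxa-3-silabicyclo[5.3.1]undec-1(10)-en-11-yl 3-methylbut-2-enoate
Product: 17 (1R,6S)-6-[(3R)-3-hydroxy-6-methylhepta-1,5-dien-2-yl]-3-methyl-2-oxocyclohex-3-en-1-yl 3-methylbut-2-enoate, via acetoxysilyl ether 16 (not isolated)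
Conditions: Pd(OAc)2 (1.1 equiv), DMSO–MeCN, 40 °C; then HF·pyridine, THF, 0 °C
Reagents that add atoms: none
Why: Saegusa–Ito oxidation, in which Pd(OAc)2 transmetallates the strained bridgehead silyl enol ether to a palladium enolate at C2 and β-hydride elimination towards C3 gives the 2-methyl enone, should open the tether in the same event, after which HF·pyridine removes the residual acetoxysilyl group from the C8 oxygen without touching C5, C6 or C8.

Step 10
Reactants: 17 (1R,6S)-6-[(3R)-3-hydroxy-6-methylhepta-1,5-dien-2-yl]-3-methyl-2-oxocyclohex-3-en-1-yl 3-methylbut-2-enoate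
Product: 19 (1S,6S)-6-[(3R)-3-(acetyloxy)-6-methylhepta-1,5-dien-2-yl]-3-methyl-2-oxocyclohex-3-en-1-yl 3-methylbut-2-enoate, via cis acetate 18 (not isolated)
Conditions: Ac2O, Et3N, DMAP (cat.), CH2Cl2, 0 °C → rt; then DBU (0.3 equiv), rt
Reagents that add atoms: acetic anhydride, CC(=O)OC(C)=O
Why: DMAP-catalysed acetylation of the allylic alcohol followed by DBU-mediated epimerisation through the C6 enolate should place the senecioate trans to the C5 branch, the diequatorial and therefore thermodynamically preferred arrangement.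

Step 11
Reactants: 19 (1S,6S)-6-[(3R)-3-(acetyloxy)-6-methylhepta-1,5-dien-2-yl]-3-methyl-2-oxocyclohex-3-en-1-yl 3-methylbut-2-enoate
Product: 20 (1S,2S,6S)-6-[(3R)-3-(acetyloxy)-6-methylhepta-1,5-dien-2-yl]-2-hydroxy-3-methylcyclohex-3-en-1-yl 3-methylbut-2-enoate
Conditions: NaBH4, CeCl3·7H2O, MeOH, −78 °C
Reagents that add atoms: none
Why: Luche reduction reduces only the enone carbonyl, and axial hydride delivery to the diequatorial half-chair, anti to the C5 branch as in related 5-substituted cyclohexenones, should set the C1 hydroxyl cis to the C5 branch and trans to the C6 ester.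

Step 12
Reactants: 20 (1S,2S,6S)-6-[(3R)-3-(acetyloxy)-6-methylhepta-1,5-dien-2-yl]-2-hydroxy-3-methylcyclohex-3-en-1-yl 3-methylbut-2-enoate
Product: 21 (1R,2R,3S,4S,6S)-4-[(3R)-3-(acetyloxy)-6-methylhepta-1,5-dien-2-yl]-2-hydroxy-1-methyl-7-oxabicyclo[4.1.0]heptan-3-yl 3-methylbut-2-enoate
Conditions: VO(acac)2 (5 mol%), tBuOOH, CH2Cl2, 0 °C → rt
Reagents that add atoms: tert-butyl hydroperoxide, CC(C)(C)OO
Why: Hydroxyl-directed epoxidation with VO(acac)2 and tBuOOH delivers oxygen to C2=C3 from the face of the C1 hydroxyl, which sets C2 and C3 with the epoxide cis to the C5 branch, and it leaves the isolated alkenes and the enoate untouched.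

Step 13
Reactants: 21 (1R,2R,3S,4S,6S)-4-[(3R)-3-(acetyloxy)-6-methylhepta-1,5-dien-2-yl]-2-hydroxy-1-methyl-7-oxabicyclo[4.1.0]heptan-3-yl 3-methylbut-2-enoate
Product: 22 (1S,3S,4S,6S)-4-[(3R)-3-(acetyloxy)-6-methylhepta-1,5-dien-2-yl]-1-methyl-2-oxo-7-oxabicyclo[4.1.0]heptan-3-yl 3-methylbut-2-enoate (target)
Conditions: Dess–Martin periodinane, NaHCO3, CH2Cl2, 0 °C → rt
Reagents that add atoms: none
Why: Dess–Martin oxidation of the secondary epoxy alcohol to the ketone under buffered conditions removes the temporary C1 stereocenter and should carry C2, C3, C5, C6 and C8 into the target unchanged.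

**Compound list**

1 | 2-chloro-N-methoxy-N-methylacetamide | ClCC(=O)N(C)OC | starting material
2 | 3-methylbut-2-enoic acid | CC(C)=CC(=O)O | starting material
3 | 2-[methoxy(methyl)amino]-2-oxoethyl 3-methylbut-2-enoate | CC(C)=CC(=O)OCC(=O)N(C)OC | intermediate
4 | prop-1-en-2-ylmagnesium bromide | C=C(C)[Mg]Br | starting material
5 | 3-methyl-2-oxobut-3-en-1-yl 3-methylbut-2-enoate | C=C(C)C(=O)COC(=O)C=C(C)C | intermediate
6 | methyl (2R)-oxirane-2-carboxylate | COC(=O)[C@H]1CO1 | starting material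
7 | (2-methylprop-1-en-1-yl)magnesium bromide | CC(C)=C[Mg]Br | starting material
8 | methyl (2R)-2-hydroxy-5-methylhex-4-enoate | COC(=O)[C@@H](CC=C(C)C)O | intermediate
9 | (2R)-2-hydroxy-N-methoxy-N,5-dimethylhex-4-enamide | CON(C)C(=O)[C@@H](CC=C(C)C)O | intermediate
10 | ethenylmagnesium bromide | C=C[Mg]Br | starting material
11 | (4R)-4-hydroxy-7-methylocta-1,6-dien-3-one | C=CC(=O)[C@@H](CC=C(C)C)O | intermediate
12 | (1Z)-2-({di(propan-2-yl)[(trifluoromethanesulfonyl)oxy]silyl}oxy)-3-methylbuta-1,3-dien-1-yl 3-methylbut-2-enoate (enol silyl triflate) | C=C(C)/C(=C/OC(=O)C=C(C)C)O[Si](C(C)C)(C(C)C)OS(=O)(=O)C(F)(F)F | intermediate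
13 | (1Z)-3-methyl-2-[({[(4R)-7-methyl-3-oxoocta-1,6-dien-4-yl]oxy}di(propan-2-yl)silyl)oxy]buta-1,3-dien-1-yl 3-methylbut-2-enoate | C=CC(=O)[C@@H](CC=C(C)C)O[Si](C(C)C)(C(C)C)O/C(=C\OC(=O)C=C(C)C)C(C)=C | intermediate
14 | (5R,7R,11R)-10-methyl-5-(3-methylbut-2-en-1-yl)-6-oxo-3,3-di(propan-2-yl)-2,4-dioxa-3-silabicyclo[5.3.1]undec-1(10)-en-11-yl 3-methylbut-2-enoate | O=C1[C@@H](CC=C(C)C)O[Si](C(C)C)(C(C)C)OC2=C(C)CC[C@@H]1[C@H]2OC(=O)C=C(C)C | intermediate
15 | (5R,7S,11R)-10-methyl-5-(3-methylbut-2-en-1-yl)-6-methylidene-3,3-di(propan-2-yl)-2,4-dioxa-3-silabicyclo[5.3.1]undec-1(10)-en-11-yl 3-methylbut-2-enoate | C=C1[C@@H](CC=C(C)C)O[Si](C(C)C)(C(C)C)OC2=C(C)CC[C@@H]1[C@H]2OC(=O)C=C(C)C | intermediate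
16 | (1R,6S)-6-[(3R)-3-({(acetyloxy)[di(propan-2-yl)]silyl}oxy)-6-methylhepta-1,5-dien-2-yl]-3-methyl-2-oxocyclohex-3-en-1-yl 3-methylbut-2-enoate (acetoxysilyl ether) | C=C([C@@H](CC=C(C)C)O[Si](C(C)C)(C(C)C)OC(C)=O)[C@@H]1CC=C(C)C(=O)[C@@H]1OC(=O)C=C(C)C | intermediate
17 | (1R,6S)-6-[(3R)-3-hydroxy-6-methylhepta-1,5-dien-2-yl]-3-methyl-2-oxocyclohex-3-en-1-yl 3-methylbut-2-enoate | C=C([C@@H](CC=C(C)C)O)[C@@H]1CC=C(C)C(=O)[C@@H]1OC(=O)C=C(C)C | intermediate
18 | (1R,6S)-6-[(3R)-3-(acetyloxy)-6-methylhepta-1,5-dien-2-yl]-3-methyl-2-oxocyclohex-3-en-1-yl 3-methylbut-2-enoate (cis acetate) | C=C([C@@H](CC=C(C)C)OC(C)=O)[C@@H]1CC=C(C)C(=O)[C@@H]1OC(=O)C=C(C)C | intermediate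
19 | (1S,6S)-6-[(3R)-3-(acetyloxy)-6-methylhepta-1,5-dien-2-yl]-3-methyl-2-oxocyclohex-3-en-1-yl 3-methylbut-2-enoate | C=C([C@@H](CC=C(C)C)OC(C)=O)[C@@H]1CC=C(C)C(=O)[C@H]1OC(=O)C=C(C)C | intermediate
20 | (1S,2S,6S)-6-[(3R)-3-(acetyloxy)-6-methylhepta-1,5-dien-2-yl]-2-hydroxy-3-methylcyclohex-3-en-1-yl 3-methylbut-2-enoate | C=C([C@@H](CC=C(C)C)OC(C)=O)[C@@H]1CC=C(C)[C@H](O)[C@H]1OC(=O)C=C(C)C | intermediate
21 | (1R,2R,3S,4S,6S)-4-[(3R)-3-(acetyloxy)-6-methylhepta-1,5-dien-2-yl]-2-hydroxy-1-methyl-7-oxabicyclo[4.1.0]heptan-3-yl 3-methylbut-2-enoate | C=C([C@@H](CC=C(C)C)OC(C)=O)[C@@H]1C[C@@H]2O[C@]2(C)[C@H](O)[C@H]1OC(=O)C=C(C)C | intermediate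
22 | (1S,3S,4S,6S)-4-[(3R)-3-(acetyloxy)-6-methylhepta-1,5-dien-2-yl]-1-methyl-2-oxo-7-oxabicyclo[4.1.0]heptan-3-yl 3-methylbut-2-enoate | C=C([C@@H](CC=C(C)C)OC(C)=O)[C@@H]1C[C@@H]2O[C@]2(C)C(=O)[C@H]1OC(=O)C=C(C)C | target

**Step count and risks**

Total step count: 13. Longest linear sequence: 11 steps (steps 3 to 13, from methyl (2R)-oxirane-2-carboxylate 6).

The three steps most likely to fail:

Step 7 (key step). What may go wrong: leakage to the electronically preferred 1,4-bridged regioisomer, a competing inverse-demand oxa-Diels–Alder reaction between the enone and the enol ether, bimolecular cycloaddition, or too small a facial bias from C8. The fallback sets out from 5 and 11 and comes back at 19; it gives up the tether and enforces the orientation with a removable sulfonyl group on C4. Ketone 5 is silylated (TBSOTf, Et3N) to the silyl dienol ether F1. Alcohol 11 is acetylated to the keto acetate F2, methylenated with the Tebbe reagent Cp2Ti(µ-CH2)(µ-Cl)AlMe2 to the diene acetate F3, and cross-metathesised with phenyl vinyl sulfone (Hoveyda–Grubbs second-generation catalyst RuCl2(H2IMes)(=CH-C6H4-2-OiPr)) to the dienyl sulfone F4. Thermal Diels–Alder reaction of F1 with F4 (toluene, 110 °C) should still form C3–C4 and C5–C6 in one operation, the nucleophilic C6 now adding to the sulfone β-carbon C5, and give the sulfonyl cycloadduct F5; without the tether the two facial diastereomers would have to be separated. Sodium amalgam (Na/Hg, Na2HPO4, MeOH) removes the sulfonyl group to give the silyl enol ether F6, and Saegusa–Ito oxidation with Pd(OAc)2 followed by the DBU equilibration used in step 10 returns to 19.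

Step 9. What may go wrong: slow transmetallation of the hindered dialkoxysilyl enol ether, β-hydride elimination towards the methyl group, or premature hydrolysis of the enol ether with loss of the regiochemical information. The fallback sets out from 15 and comes back at 17: bromination of the silyl enol ether at C2 with NBS (THF, −78 °C) and work-up with HF·pyridine should give the bromo ketone F7, and dehydrobromination with Li2CO3 and LiBr in DMF at 100 °C then gives 17.

Step 11. What may go wrong: hydride delivery to the other face through a conformer with an axial C6 ester, or 1,2-acyl migration from O6 to O1 under the borohydride conditions. The fallback sets out from 19 and comes back at 20: the C1 epimer F8 formed in that case is inverted by a Mitsunobu reaction with chloroacetic acid (PPh3, DIAD) to the chloroacetate F9, and the chloroacetyl group is removed selectively with thiourea and NaHCO3 in ethanol to give 20.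

**Further compounds**

F1 | step 7 | (1Z)-2-{[tert-butyl(dimethyl)silyl]oxy}-3-methylbuta-1,3-dien-1-yl 3-methylbut-2-enoate | C=C(C)/C(=C/OC(=O)C=C(C)C)O[Si](C)(C)C(C)(C)C
F2 | step 7 | (4R)-7-methyl-3-oxoocta-1,6-dien-4-yl acetate | C=CC(=O)[C@@H](CC=C(C)C)OC(C)=O
F3 | step 7 | (4R)-7-methyl-3-methylideneocta-1,6-dien-4-yl acetate | C=CC(=C)[C@@H](CC=C(C)C)OC(C)=O
F4 | step 7 | (1E,4R)-1-(benzenesulfonyl)-7-methyl-3-methylideneocta-1,6-dien-4-yl acetate | O=S(=O)(/C=C/C(=C)[C@@H](CC=C(C)C)OC(C)=O)c1ccccc1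
F5 | step 7 | (1S,5S,6S)-6-[(3R)-3-(acetyloxy)-6-methylhepta-1,5-dien-2-yl]-5-(benzenesulfonyl)-2-{[tert-butyl(dimethyl)silyl]oxy}-3-methylcyclohex-2-en-1-yl 3-methylbut-2-enoate | C=C([C@@H](CC=C(C)C)OC(C)=O)[C@@H]1[C@@H](S(=O)(=O)c2ccccc2)CC(C)=C(O[Si](C)(C)C(C)(C)C)[C@H]1OC(=O)C=C(C)C
F6 | step 7 | (1S,6S)-6-[(3R)-3-(acetyloxy)-6-methylhepta-1,5-dien-2-yl]-2-{[tert-butyl(dimethyl)silyl]oxy}-3-methylcyclohex-2-en-1-yl 3-methylbut-2-enoate | C=C([C@@H](CC=C(C)C)OC(C)=O)[C@@H]1CCC(C)=C(O[Si](C)(C)C(C)(C)C)[C@H]1OC(=O)C=C(C)C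
F7 | step 9 | (1R,6S)-3-bromo-6-[(3R)-3-hydroxy-6-methylhepta-1,5-dien-2-yl]-3-methyl-2-oxocyclohexyl 3-methylbut-2-enoate (C3 epimers) | C=C([C@@H](CC=C(C)C)O)[C@@H]1CCC(C)(Br)C(=O)[C@@H]1OC(=O)C=C(C)C
F8 | step 11 | (1S,2R,6S)-6-[(3R)-3-(acetyloxy)-6-methylhepta-1,5-dien-2-yl]-2-hydroxy-3-methylcyclohex-3-en-1-yl 3-methylbut-2-enoate | C=C([C@@H](CC=C(C)C)OC(C)=O)[C@@H]1CC=C(C)[C@@H](O)[C@H]1OC(=O)C=C(C)C
F9 | step 11 | (1S,2S,6S)-6-[(3R)-3-(acetyloxy)-6-methylhepta-1,5-dien-2-yl]-2-[(chloroacetyl)oxy]-3-methylcyclohex-3-en-1-yl 3-methylbut-2-enoate | C=C([C@@H](CC=C(C)C)OC(C)=O)[C@@H]1CC=C(C)[C@H](OC(=O)CCl)[C@H]1OC(=O)C=C(C)C
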